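## Structural features

The target (C24H18O11) is an achiral polyphenol of four benzene rings in a row. Ring A (3,5-dihydroxyphenyl) is joined through an ether oxygen to ring B (1,3,5-trioxygenated, one free hydroxyl), ring B through a second ether oxygen to C1 of ring C, and C5 of ring C through a carbon–carbon bond to ring D (2,4,6-trihydroxyphenyl). Ring C is the only unsymmetrical ring and is pentasubstituted: O-aryl at C1, OH at C2, H at C3, OH at C4, ring D at C5, OH at C6. There is no stereocentre, so none stand next to each other, and the C5–ring D axis is not a stereogenic unit because ring D is symmetrical about it. The fragile features are the nine free phenols on electron-rich rings: ring C is a hydroquinone monoaryl ether (O1 para to O4) that oxidises easily to a quinone, and the phloroglucinol-type rings are strongly nucleophilic, so all hydroxyls must stay masked until the last step. The real difficulty is ring C: O1 must be told apart from three other oxygens on the same ring, the O1–ring B ether is flanked by two ortho oxygens, and the C5–ring D bond carries four ortho oxygens. The key step uses the para pair O1/O4 with the adjacent aryl (C5) and oxygen (C6): C4, C5, C6 and C1 map onto the four carbons of an aryl-alkoxy-cyclobutenone from a squarate, and C2 (oxygen) and C3 (hydrogen) come from a 1-alkoxyvinyl group. Thermal ring expansion then forms the C3–C4 bond and delivers O4 free and O1 capped.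

## Logic of the disconnections

19 to 18. The nine O–H bonds are traced back to nine O–alkyl bonds (seven methyl, one ethyl, one isopropyl). The free nonaphenol cannot be carried through C–O or C–C bond formation, and every one of these alkyl groups arrives with a building block, so no separate protection steps are spent. The forward step must cleave three kinds of alkyl aryl ether with one reagent and leave the two diaryl ethers and the biaryl bond intact.

18 to 14 and 17. The bond between O1 of ring C and its ring B carbon is cut. This splits the molecule into two halves of similar size, and in 14 the oxygen to be arylated is the only free hydroxyl. The forward step is a C–O coupling of a di-ortho-alkoxy phenoxide, so the halide partner must be free of ortho substituents, which 17 is. An aryne-based O-arylation was weighed for this bond; it tolerates hindrance but needs a silyl triflate precursor of the ring A–B unit that costs several steps, so a copper coupling is preferred and a metal-free arylation is held in reserve.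

17 to 15 and 16. The ether bond between the ring A oxygen and ring B is cut, giving two simple benzenes. The forward step must couple at the carbon–iodine bond of 16 and leave the carbon–bromine bond for the later coupling.

14 to 13 to 12. The O4–methyl bond and then the O1 acetal bond are traced back. The ring expansion delivers O4 free and O1 capped, the reverse of what the coupling needs, and two simple operations exchange the roles. The cap on O1 must survive basic methylation and then come off under conditions that leave methyl, ethyl and isopropyl aryl ethers alone; an acetal does both.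

12 to 9. The C3–C4 bond of ring C is cut and ring C is contracted to a cyclobutenone carrying a 1-ethoxyvinyl group and the capped oxygen on its sp3 carbon. A pentasubstituted benzene with four differentiated oxygens becomes a squarate adduct in which every position is set by carbonyl addition. The forward step needs the ring oxygen to rotate outward on opening, and the enol ether and acetal to survive about 110 °C.

9 to 5 and 6. The bond between the quaternary ring carbon and the vinyl carbon, and the O–CH2 bond of the cap, are cut. This leaves a cyclobutenedione and a two-carbon vinyl ether. The forward step needs 1,2-addition at the carbonyl next to the isopropoxy-bearing carbon and efficient capture of a crowded tertiary alkoxide.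

5 to 1 and 2. The bond between ring D and the four-membered ring, the future C5–ring D biaryl bond, is cut. The crowded biaryl bond is thus made by adding an aryllithium to a carbonyl group, with no cross-coupling at a tetra-ortho-substituted axis. The forward step needs mono-addition and a clean acid-induced transposition to the dione.

## Other disconnections considered

Alternative 1: Both aryl–oxygen bonds of ring B are cut. In the forward direction the cationic complex A1, a CpRu fragment of divalent ruthenium bound η6 to 1,3-dichloro-5-methoxybenzene, would take the phenoxide of 15 and then the phenoxide of the ring C–D phenol A2 in two successive SNAr reactions in one pot. This would give the complex A3, and photolytic release of the arene and global demethylation would follow.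
- In its favour: the metal turns an electron-rich chloroarene into a strong SNAr electrophile near room temperature; the nucleophile attacks an unhindered ring carbon on the face away from the metal; the first aryloxy group lowers the electrophilicity, which helps to hold the mono-substitution stage; protection is uniform (methyl only).
- Against it here: ruthenium is used stoichiometrically and a decomplexation step is added; the second substitution must occur on a complex already deactivated by two oxygen donors, with the more hindered nucleophile; and A2 is left unsolved. A2 contains the tetra-ortho-oxygenated biaryl bond and one free hydroxyl among six oxygens, which is exactly what the chosen ring expansion supplies.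
- Comparison: for the ether-forming stage alone this alternative is the equal or the better of the chosen plan (milder, two bonds in one operation against steps 6 and 7). For the whole molecule it is longer and rests on a stoichiometric precious metal. Mechanistically it is ionic addition–elimination on a metal-bound arene, against a pericyclic construction of ring C.

Alternative 2: A carbon–carbon bond inside ring D is cut, between its C1 and an oxygenated ortho carbon, so that ring D is unfolded into a 3,5-dioxohexanoate chain attached by a benzylic CH2 to C5 of ring C (ester A4). In the forward direction base would form the chain polyanion, the benzylic carbon would attack the ester carbon in an intramolecular Claisen condensation, and the triketone would enolise to the triol A5.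
- In its favour: the folding is biomimetic; the biaryl bond is never made by coupling, since it already exists as an aryl–CH2 bond; ring D appears with three free hydroxyls, so three fewer ethers remain to be cleaved.
- Against it here: the benzylic carbon that must attack is the least acidic position of the chain and is flanked by two ortho methoxy groups; the enol oxygen at the distal ketone can attack the ester instead and give a 4-hydroxypyranone; and A4 requires ring C with a one-carbon handle at C5 and the complete ring A–B ether already in place, so the substitution problem of ring C is not addressed. The ring closure would also be the last C–C bond, made on the most advanced material.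
- Comparison: on avoiding a biaryl cross-coupling the two plans are equal. On the final deprotection load of ring D this alternative is better. On overall step count and on control of ring C the chosen plan is stronger, because the squarate fixes every position of ring C in three steps.

Alternative 3: The C5–C6 and C3–C4 bonds of ring C are cut, giving the 4-aryloxy-3-ethoxycyclobutenone A6 (carrying rings A and B) and the ring D siloxyalkyne A7. In the forward direction heating would open A6 to a vinylketene, which would add to A7 in a [2+2] sense; the new vinylcyclobutenone would open and close by a six-electron electrocyclisation to the phenol A8 (Danheiser benzannulation).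
- In its favour: it is the most convergent plan, all four rings being united in one step; the ring A–B ether is already on the cyclobutenone, so no hindered O-arylation at C1 is needed; the polarity of the siloxyalkyne fixes the regiochemistry.
- Against it here: A6 has an aryloxy group and an acidic hydrogen on its sp3 carbon and no secure preparation; the alkyne carbon of A7 that must bond to the ketene is screened by two ortho methoxy groups; and A7 itself must come from a hindered aryl ester by ynolate homologation.
- Comparison: the mechanism is close kin to the chosen one (cyclobutenone opening, ketene, six-electron closure), so on mechanistic footing the two are equal. On convergence and step count after ring formation this alternative is better. The chosen plan is stronger in the reliability of its inputs: squarate additions with regiochemistry enforced by vinylogous ester deactivation, and a biaryl bond that arises from a carbonyl addition.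

Key step: step 3

Remark on the chemistry: 16 is taken as a commercial building block. The only stereochemical element in the route is the racemic quaternary carbon of 4, 8 and 9, which step 3 erases. Simple phenoxide salts and copper- or boron-bound species of no defined composition are not numbered.

## Route

Step 1
Reactants: 1 1,3,5-trimethoxybenzene; 2 diisopropyl squarate [3,4-di(propan-2-yloxy)cyclobut-3-ene-1,2-dione]
Product: 5 3-(propan-2-yloxy)-4-(2,4,6-trimethoxyphenyl)cyclobut-3-ene-1,2-dione, via 2,4,6-trimethoxyphenyllithium 3 (not isolated), via carbinol adduct 4 (not isolated)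
Conditions: n-BuLi, THF, 0 °C to rt; 2, THF, −78 °C; 1 M HCl quench; crude, conc. HCl (cat.), CH2Cl2, rt
Reagents that add atoms: water, O (supplies the new carbonyl oxygen; the carbinol oxygen leaves as water)
Why: Lithiation between two methoxy groups gives 3, which should add once to a squarate carbonyl at low temperature; acid ionises carbinol 4 to an alkoxy-stabilised cyclobutenyl cation that is hydrolysed at the distal isopropoxy carbon with loss of propan-2-ol (squarate 1,2-addition then acid-induced transposition to a 3-alkoxy-4-arylcyclobutenedione).

Step 2
Reactants: 5 3-(propan-2-yloxy)-4-(2,4,6-trimethoxyphenyl)cyclobut-3-ene-1,2-dione; 6 ethyl vinyl ether (ethoxyethene)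
Product: 9 4-(1-ethoxyethenyl)-4-(methoxymethoxy)-3-(propan-2-yloxy)-2-(2,4,6-trimethoxyphenyl)cyclobut-2-en-1-one (racemic), via 1-ethoxyvinyllithium 7 (not isolated), via lithium alkoxide adduct 8 (not isolated)
Conditions: 6 (excess), t-BuLi, THF, −78 to 0 °C; 5, THF, −78 °C; MOMCl, DMPU, −78 °C to rt
Reagents that add atoms: chloromethyl methyl ether (MOMCl), COCCl
Why: α-Lithiated ethyl vinyl ether 7 should add 1,2 to the carbonyl next to the isopropoxy-bearing carbon, because the other carbonyl is the end of a vinylogous ester and is also screened by the di-ortho-substituted aryl group; alkoxide 8 is then O-alkylated by the very reactive chloromethyl ether (Williamson-type capture). The new quaternary carbon forms as a racemate and is destroyed in step 3.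

Step 3
Reactants: 9 4-(1-ethoxyethenyl)-4-(methoxymethoxy)-3-(propan-2-yloxy)-2-(2,4,6-trimethoxyphenyl)cyclobut-2-en-1-one (racemic)
Product: 12 5-ethoxy-4-(methoxymethoxy)-3-(propan-2-yloxy)-2-(2,4,6-trimethoxyphenyl)phenol, via dienylketene 10 (not isolated), via cyclohexa-2,4-dienone tautomer 11 (not isolated)
Conditions: PhMe (degassed), 110 °C, Ar, base-washed glassware
Reagents that add atoms: none
Why: This is a Moore rearrangement: thermal conrotatory four-electron opening of the bond between the carbonyl carbon and the sp3 carbon of the cyclobutenone gives dienylketene 10. The oxygen donor on the sp3 carbon prefers to rotate outward, which turns the 1-ethoxyvinyl group inward, cis to the ketene; since the opening is reversible, any ketene of the other geometry should reclose and be funnelled through 10. A thermally allowed six-electron electrocyclisation then joins the ketene carbon to the terminal CH2 of the vinyl ether, forming the C3–C4 bond and closing ring C, the only ring made, as dienone 11 by a pericyclic closure. Tautomerisation of 11 to phenol 12 is driven by aromatisation and makes the sequence irreversible. No stereocentre is created and the one in 9 disappears. The closest known reaction type is the thermal ring expansion of squarate-derived 4-alkenyl-4-alkoxy- or 4-hydroxycyclobutenones to hydroquinone monoethers or quinones. The selectivity needed is regiochemical and is already fixed in 9 by steps 1 and 2: the aryl-bearing and isopropoxy-bearing ring carbons become C5 and C6, the capped oxygen becomes O1 and the ketene oxygen becomes the free O4 hydroxyl. Degassed solvent and acid-free glassware protect the enol ether, the acetal and the electron-rich phenol.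

Step 4
Reactants: 12 5-ethoxy-4-(methoxymethoxy)-3-(propan-2-yloxy)-2-(2,4,6-trimethoxyphenyl)phenol
Product: 13 1-ethoxy-5-methoxy-2-(methoxymethoxy)-3-(propan-2-yloxy)-4-(2,4,6-trimethoxyphenyl)benzene
Conditions: MeI, K2CO3, acetone, 50 °C
Reagents that add atoms: iodomethane, CI
Why: Williamson methylation of the only free phenol (O4); the acetal and the aryl ethers are inert to carbonate and iodomethane.

Step 5
Reactants: 13 1-ethoxy-5-methoxy-2-(methoxymethoxy)-3-(propan-2-yloxy)-4-(2,4,6-trimethoxyphenyl)benzene
Product: 14 6-ethoxy-4-methoxy-2-(propan-2-yloxy)-3-(2,4,6-trimethoxyphenyl)phenol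
Conditions: conc. HCl (cat.), MeOH, 50 °C
Reagents that add atoms: none
Why: Acid-catalysed acetal exchange with methanol (MOM cleavage) should free O1 alone; methyl, ethyl and isopropyl aryl ethers and the biaryl are stable to dilute methanolic acid at this temperature.

Step 6
Reactants: 15 3,5-dimethoxyphenol; 16 1-bromo-3-iodo-5-methoxybenzene
Product: 17 1-bromo-3-(3,5-dimethoxyphenoxy)-5-methoxybenzene
Conditions: CuI (10 mol %), picolinic acid (20 mol %), K3PO4, DMSO, 80 °C; 16 in slight excess
Reagents that add atoms: none
Why: Ligand-accelerated Ullmann diaryl ether synthesis; the copper phenoxide should react much faster at the carbon–iodine bond than at the carbon–bromine bond, so the bromide is kept for step 7.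

Step 7
Reactants: 14 6-ethoxy-4-methoxy-2-(propan-2-yloxy)-3-(2,4,6-trimethoxyphenyl)phenol; 17 1-bromo-3-(3,5-dimethoxyphenoxy)-5-methoxybenzene
Product: 18 2-[3-(3,5-dimethoxyphenoxy)-5-methoxyphenoxy]-1-ethoxy-5-methoxy-3-(propan-2-yloxy)-4-(2,4,6-trimethoxyphenyl)benzene
Conditions: CuI (20 mol %), picolinic acid (40 mol %), K3PO4, DMSO, 100 °C, Ar; 17 in excess
Reagents that add atoms: none
Why: Ullmann-type C–O coupling under picolinic acid–copper conditions suited to ortho-substituted phenols; O1 is the only free hydroxyl of 14, so the site is unambiguous, and bromide 17 has no ortho substituent, which offsets the crowding of the phenoxide.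

Step 8
Reactants: 18 2-[3-(3,5-dimethoxyphenoxy)-5-methoxyphenoxy]-1-ethoxy-5-methoxy-3-(propan-2-yloxy)-4-(2,4,6-trimethoxyphenyl)benzene
Product: 19 3-[3-(3,5-dihydroxyphenoxy)-5-hydroxyphenoxy]-[1,1'-biphenyl]-2,2',4,4',6,6'-hexol (target)
Conditions: BBr3 (excess), CH2Cl2, −78 °C to rt; H2O, 0 °C, Ar
Reagents that add atoms: none
Why: Lewis acid-mediated ether cleavage: BBr3 binds each alkoxy oxygen and bromide removes the methyl and ethyl groups (SN2) and the isopropyl group (SN1-like), while the diaryl ether and biaryl bonds are not attacked; aqueous work-up hydrolyses the aryloxyboron species to the nonaphenol.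

## Compound list

1 | 1,3,5-trimethoxybenzene | COc1cc(OC)cc(OC)c1 | starting material
2 | diisopropyl squarate [3,4-di(propan-2-yloxy)cyclobut-3-ene-1,2-dione] | CC(C)OC1=C(OC(C)C)C(=O)C1=O | starting material
3 | (2,4,6-trimethoxyphenyl)lithium | [Li]c1c(OC)cc(OC)cc1OC | intermediate
4 | 4-hydroxy-2,3-di(propan-2-yloxy)-4-(2,4,6-trimethoxyphenyl)cyclobut-2-en-1-one (racemic) | O=C1C(OC(C)C)=C(OC(C)C)C1(O)c1c(OC)cc(OC)cc1OC | intermediate
5 | 3-(propan-2-yloxy)-4-(2,4,6-trimethoxyphenyl)cyclobut-3-ene-1,2-dione | O=C1C(=O)C(OC(C)C)=C1c1c(OC)cc(OC)cc1OC | intermediate
6 | ethyl vinyl ether (ethoxyethene) | C=COCC | starting material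
7 | (1-ethoxyethenyl)lithium | [Li]C(=C)OCC | intermediate
8 | lithium 1-(1-ethoxyethenyl)-4-oxo-2-(propan-2-yloxy)-3-(2,4,6-trimethoxyphenyl)cyclobut-2-en-1-olate (racemic) | [Li+].[O-]C1(C(=C)OCC)C(OC(C)C)=C(c2c(OC)cc(OC)cc2OC)C1=O | intermediate
9 | 4-(1-ethoxyethenyl)-4-(methoxymethoxy)-3-(propan-2-yloxy)-2-(2,4,6-trimethoxyphenyl)cyclobut-2-en-1-one (racemic) | O=C1C(c2c(OC)cc(OC)cc2OC)=C(OC(C)C)C1(OCOC)C(=C)OCC | intermediate
10 | (3Z)-5-ethoxy-4-(methoxymethoxy)-3-(propan-2-yloxy)-2-(2,4,6-trimethoxyphenyl)hexa-1,3,5-trien-1-one | O=C=C(c1c(OC)cc(OC)cc1OC)/C(OC(C)C)=C(/OCOC)C(=C)OCC | intermediate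
11 | 5-ethoxy-4-(methoxymethoxy)-3-(propan-2-yloxy)-2-(2,4,6-trimethoxyphenyl)cyclohexa-2,4-dien-1-one | O=C1CC(OCC)=C(OCOC)C(OC(C)C)=C1c1c(OC)cc(OC)cc1OC | intermediate
12 | 5-ethoxy-4-(methoxymethoxy)-3-(propan-2-yloxy)-2-(2,4,6-trimethoxyphenyl)phenol | Oc1cc(OCC)c(OCOC)c(OC(C)C)c1-c1c(OC)cc(OC)cc1OC | intermediate
13 | 1-ethoxy-5-methoxy-2-(methoxymethoxy)-3-(propan-2-yloxy)-4-(2,4,6-trimethoxyphenyl)benzene | COc1cc(OCC)c(OCOC)c(OC(C)C)c1-c1c(OC)cc(OC)cc1OC | intermediate
14 | 6-ethoxy-4-methoxy-2-(propan-2-yloxy)-3-(2,4,6-trimethoxyphenyl)phenol | COc1cc(OCC)c(O)c(OC(C)C)c1-c1c(OC)cc(OC)cc1OC | intermediate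
15 | 3,5-dimethoxyphenol | COc1cc(O)cc(OC)c1 | starting material
16 | 1-bromo-3-iodo-5-methoxybenzene | COc1cc(Br)cc(I)c1 | starting material
17 | 1-bromo-3-(3,5-dimethoxyphenoxy)-5-methoxybenzene | COc1cc(Br)cc(Oc2cc(OC)cc(OC)c2)c1 | intermediate
18 | 2-[3-(3,5-dimethoxyphenoxy)-5-methoxyphenoxy]-1-ethoxy-5-methoxy-3-(propan-2-yloxy)-4-(2,4,6-trimethoxyphenyl)benzene | COc1cc(OC)cc(Oc2cc(OC)cc(Oc3c(OCC)cc(OC)c(-c4c(OC)cc(OC)cc4OC)c3OC(C)C)c2)c1 | intermediate
19 | 3-[3-(3,5-dihydroxyphenoxy)-5-hydroxyphenoxy]-[1,1'-biphenyl]-2,2',4,4',6,6'-hexol | Oc1cc(O)cc(Oc2cc(O)cc(Oc3c(O)cc(O)c(-c4c(O)cc(O)cc4O)c3O)c2)c1 | target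

## Step count and least certain steps

Total: 8 steps. Longest linear sequence: 7 steps (1, 2, 3, 4, 5, 7, 8); step 6 is a one-step branch.

Step 3 (key step). The most likely failures are three: loss of the acetal or hydrolysis of the enol ether by traces of acid during heating; diversion of the reversibly formed ketene by attack of the acetal oxygen, with loss of the methoxymethyl group, if inward rotation of the bulky ethoxyvinyl group is slow; and air oxidation of the electron-rich phenol on isolation. The fallback sets out from 5 and changes the substrate class and the way O1 is unveiled. Alkoxide 8 is made as in step 2 but capped with TBSOTf to give 4-[(tert-butyldimethylsilyl)oxy]-4-(1-ethoxyethenyl)-3-(propan-2-yloxy)-2-(2,4,6-trimethoxyphenyl)cyclobut-2-en-1-one F1, whose silyl ether oxygen is a poorer nucleophile toward the ketene and has no ionisable acetal carbon. Thermolysis in toluene should give 4-[(tert-butyldimethylsilyl)oxy]-5-ethoxy-3-(propan-2-yloxy)-2-(2,4,6-trimethoxyphenyl)phenol F2. Methylation (MeI, K2CO3, acetone, rt) should give tert-butyl[6-ethoxy-4-methoxy-2-(propan-2-yloxy)-3-(2,4,6-trimethoxyphenyl)phenoxy]dimethylsilane F3, and fluoride (TBAF, THF, 0 °C) removes the silyl group without acid. The fallback comes back to the route at 14.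

Step 7. The most likely failure is slow C–O bond formation at copper, because the phenoxide oxygen of 14 lies between an ethoxy group and an isopropoxy group that is pushed toward it by ring D; reduction of the carbon–bromine bond of 17 and oxidative decay of the phenoxide would then compete. The fallback sets out from 14 and 16 and reverses the order of the two ether bonds. Oxidation of 16 with mCPBA and TsOH and capture by 1 gives (3-bromo-5-methoxyphenyl)(2,4,6-trimethoxyphenyl)iodonium 4-methylbenzenesulfonate F4. The potassium phenoxide of 14 (t-BuOK, THF, rt) is arylated by F4 without metal through ligand coupling at trivalent iodine, a reaction type that accepts di-ortho-substituted phenoxides and transfers the less electron-rich aryl group, to give 1-bromo-3-[6-ethoxy-4-methoxy-2-(propan-2-yloxy)-3-(2,4,6-trimethoxyphenyl)phenoxy]-5-methoxybenzene F5. A copper-catalysed coupling of F5 with the unhindered phenol 15 (conditions of step 6, 100 °C) comes back to the route at 18.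

Step 2. The most likely failure is incomplete O-alkylation of the crowded tertiary alkoxide 8, which on warming can revert or fragment by alkoxide-accelerated ring opening; residual t-BuLi adding to 5 is a second risk if metalation of 6 is incomplete. The fallback sets out from 5 and separates addition from protection. Alkoxide 8 is quenched at −78 °C with buffered NH4Cl and the carbinol 4-(1-ethoxyethenyl)-4-hydroxy-3-(propan-2-yloxy)-2-(2,4,6-trimethoxyphenyl)cyclobut-2-en-1-one F6 is isolated. It is then protected under non-anionic conditions (MOMCl, i-Pr2NEt, Bu4NI cat., CH2Cl2, 0 °C to rt), coming back to the route at 9.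

Step 8. The most likely failures are incomplete cleavage of the ethyl ether and of the methoxy groups beside the biaryl axis, which would give mixtures of partial ethers that cannot be separated as free polyphenols, and oxidative darkening of the nonaphenol during work-up. The fallback sets out from 18 and changes the isolation from direct to derivatise, purify and release. The crude product of the BBr3 treatment is acetylated at once (Ac2O, pyridine, DMAP cat.) to 3-{3-[3,5-bis(acetyloxy)phenoxy]-5-(acetyloxy)phenoxy}-[1,1'-biphenyl]-2,2',4,4',6,6'-hexayl hexaacetate F7, which should be stable to air and silica and separable from partly dealkylated material. Acid methanolysis under argon (HCl in MeOH, rt) then comes back to the route at 19.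

## Further compounds

F1 | step 3 | 4-[(tert-butyldimethylsilyl)oxy]-4-(1-ethoxyethenyl)-3-(propan-2-yloxy)-2-(2,4,6-trimethoxyphenyl)cyclobut-2-en-1-one (racemic) | O=C1C(c2c(OC)cc(OC)cc2OC)=C(OC(C)C)C1(O[Si](C)(C)C(C)(C)C)C(=C)OCC
F2 | step 3 | 4-[(tert-butyldimethylsilyl)oxy]-5-ethoxy-3-(propan-2-yloxy)-2-(2,4,6-trimethoxyphenyl)phenol | Oc1cc(OCC)c(O[Si](C)(C)C(C)(C)C)c(OC(C)C)c1-c1c(OC)cc(OC)cc1OC
F3 | step 3 | tert-butyl[6-ethoxy-4-methoxy-2-(propan-2-yloxy)-3-(2,4,6-trimethoxyphenyl)phenoxy]dimethylsilane | COc1cc(OCC)c(O[Si](C)(C)C(C)(C)C)c(OC(C)C)c1-c1c(OC)cc(OC)cc1OC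
F4 | step 7 | (3-bromo-5-methoxyphenyl)(2,4,6-trimethoxyphenyl)iodonium 4-methylbenzenesulfonate | COc1cc(Br)cc([I+]c2c(OC)cc(OC)cc2OC)c1.Cc1ccc(cc1)S(=O)(=O)[O-]
F5 | step 7 | 1-bromo-3-[6-ethoxy-4-methoxy-2-(propan-2-yloxy)-3-(2,4,6-trimethoxyphenyl)phenoxy]-5-methoxybenzene | COc1cc(Br)cc(Oc2c(OCC)cc(OC)c(-c3c(OC)cc(OC)cc3OC)c2OC(C)C)c1
F6 | step 2 | 4-(1-ethoxyethenyl)-4-hydroxy-3-(propan-2-yloxy)-2-(2,4,6-trimethoxyphenyl)cyclobut-2-en-1-one (racemic) | O=C1C(c2c(OC)cc(OC)cc2OC)=C(OC(C)C)C1(O)C(=C)OCC
F7 | step 8 | 3-{3-[3,5-bis(acetyloxy)phenoxy]-5-(acetyloxy)phenoxy}-[1,1'-biphenyl]-2,2',4,4',6,6'-hexayl hexaacetate | CC(=O)Oc1cc(OC(C)=O)cc(Oc2cc(OC(C)=O)cc(Oc3c(OC(C)=O)cc(OC(C)=O)c(-c4c(OC(C)=O)cc(OC(C)=O)cc4OC(C)=O)c3OC(C)=O)c2)c1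
A1 | alternative 1 | (η5-cyclopentadienyl)(η6-1,3-dichloro-5-methoxybenzene)ruthenium hexafluorophosphate | COc1cc(Cl)cc(Cl)c1.[CH-]1C=CC=C1.[Ru+2].F[P-](F)(F)(F)(F)F
A2 | alternative 1 | 2,4,6-trimethoxy-3-(2,4,6-trimethoxyphenyl)phenol | COc1cc(OC)c(-c2c(OC)cc(OC)cc2OC)c(OC)c1O
A3 | alternative 1 | CpRu hexafluorophosphate complex of the nonamethyl ether of the target, bound at ring B | COc1cc(OC)cc(Oc2cc(OC)cc(Oc3c(OC)cc(OC)c(-c4c(OC)cc(OC)cc4OC)c3OC)c2)c1.[CH-]1C=CC=C1.[Ru+2].F[P-](F)(F)(F)(F)F
A4 | alternative 2 | methyl 6-{3-[3-(3,5-dimethoxyphenoxy)-5-methoxyphenoxy]-2,4,6-trimethoxyphenyl}-3,5-dioxohexanoate | COC(=O)CC(=O)CC(=O)Cc1c(OC)cc(OC)c(Oc2cc(OC)cc(Oc3cc(OC)cc(OC)c3)c2)c1OC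
A5 | alternative 2 | 2-{3-[3-(3,5-dimethoxyphenoxy)-5-methoxyphenoxy]-2,4,6-trimethoxyphenyl}benzene-1,3,5-triol | COc1cc(OC)c(-c2c(O)cc(O)cc2O)c(OC)c1Oc1cc(OC)cc(Oc2cc(OC)cc(OC)c2)c1
A6 | alternative 3 | 4-[3-(3,5-dimethoxyphenoxy)-5-methoxyphenoxy]-3-ethoxycyclobut-2-en-1-one (racemic) | CCOC1=CC(=O)C1Oc1cc(OC)cc(Oc2cc(OC)cc(OC)c2)c1
A7 | alternative 3 | triisopropyl{[(2,4,6-trimethoxyphenyl)ethynyl]oxy}silane | COc1cc(OC)c(C#CO[Si](C(C)C)(C(C)C)C(C)C)c(OC)c1
A8 | alternative 3 | 2-[3-(3,5-dimethoxyphenoxy)-5-methoxyphenoxy]-3-ethoxy-6-(2,4,6-trimethoxyphenyl)-5-[(triisopropylsilyl)oxy]phenol | CCOc1cc(O[Si](C(C)C)(C(C)C)C(C)C)c(-c2c(OC)cc(OC)cc2OC)c(O)c1Oc1cc(OC)cc(Oc2cc(OC)cc(OC)c2)c1
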